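**Retrosynthetic overview**
1. Target 27 ⇐ 26 by C–Br hydrogenolysis; the bromine only blocks the one free ring position of the aryl fragment so that it cannot alkylate itself.
2. 26 ⇐ flavanone 13 + o-quinone methide 25 (from benzhydrol 24): intermolecular Michael addition of C8 of 13 to 25 under a chiral phosphoric acid. This is the key C–C bond and sets the methine centre.
3. 13 ⇐ chromone 11 by Rh-catalysed asymmetric 1,4-addition of PhB(OH)2 (sets C2). 11 ⇐ o-hydroxyacetophenone 9 ⇐ phenol 4, whose two ortho positions are equivalent, so the ring A substitution pattern is fixed by symmetry. 4 ⇐ 2-methylresorcinol by C–H borylation/oxidation.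
4. 24 ⇐ aldehyde 23 + PhMgBr. 23 ⇐ 2,4,6-trihydroxybenzaldehyde by selective bis-MOM protection, CHO→CH3, O-methylation, ortho-lithiation/formylation between the two OMOM groups, and bromination.
5. Ring order: both benzene rings are bought; ring C (the pyranone) is the only ring formed, in step 7.

Abbreviations: MOM = methoxymethyl; dtbpy = 4,4'-di-tert-butyl-2,2'-bipyridine; (S)-MeO-F12-BIPHEP = (S)-6,6'-dimethoxy-2,2'-bis[bis(3,4,5-trifluorophenyl)phosphino]biphenyl; TRIP = 3,3'-bis(2,4,6-triisopropylphenyl)-1,1'-binaphthyl-2,2'-diyl hydrogen phosphate.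

Assumption: the facial sense of the catalyst-controlled step 8 is assigned by analogy with related substrates, is checked on first use, and the mirror-image ligand is taken if it proves opposite. In step 17 the sense is also checked on first use, and whichever enantiomer of the acid delivers 26 is taken.

**Route**

Step 1
Reactants: 1 2-methylresorcinol
Product: 2 1,3-bis(methoxymethoxy)-2-methylbenzene
Conditions: NaH, MOMCl (2.4 equiv), DMF, 0 °C → rt
Reagents that add atoms: chloromethyl methyl ether, COCCl
Why: Williamson-type O-alkylation of both phenoxides gives MOM ethers that survive the borylation, organolithium and rhodium steps and come off with mild acid.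

Step 2
Reactants: 2 1,3-bis(methoxymethoxy)-2-methylbenzene
Product: 4 3,5-bis(methoxymethoxy)-4-methylphenol, via pinacol arylboronate 3 (not isolated)
Conditions: [Ir(OMe)(cod)]2 (1.5 mol %), dtbpy (3 mol %), B2pin2 (1.0 equiv), THF, 80 °C; then 30% H2O2, aq NaOH, 0 °C
Reagents that add atoms: bis(pinacolato)diboron, CC1(C)OB(OC1(C)C)B1OC(C)(C)C(C)(C)O1 (boron is carried only in 3); hydrogen peroxide, OO
Why: Sterically controlled iridium-catalysed C–H borylation (Hartwig–Miyaura type) takes the only ring C–H with no ortho substituent (para to the methyl), and oxidation of the C–B bond gives a phenol whose two ortho positions are equivalent.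

Step 3
Reactants: 4 3,5-bis(methoxymethoxy)-4-methylphenol
Product: 5 2-bromo-3,5-bis(methoxymethoxy)-4-methylphenol
Conditions: NBS (1.0 equiv), CH2Cl2, –78 → 0 °C
Reagents that add atoms: N-bromosuccinimide, O=C1CCC(=O)N1Br
Why: Electrophilic aromatic bromination ortho to the free OH can give only one monobromide because the para position carries the methyl and the two ortho sites are equivalent.

Step 4
Reactants: 5 2-bromo-3,5-bis(methoxymethoxy)-4-methylphenol
Product: 6 1-(benzyloxy)-2-bromo-3,5-bis(methoxymethoxy)-4-methylbenzene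
Conditions: BnBr, K2CO3, DMF, rt
Reagents that add atoms: benzyl bromide, BrCc1ccccc1
Why: Williamson ether synthesis masks the phenol for the organolithium step with a group that is later removed by hydrogenolysis without touching the MOM ethers.

Step 5
Reactants: 6 1-(benzyloxy)-2-bromo-3,5-bis(methoxymethoxy)-4-methylbenzene
Product: 8 1-[6-(benzyloxy)-2,4-bis(methoxymethoxy)-3-methylphenyl]ethan-1-one, via aryllithium 7 (not isolated)
Conditions: n-BuLi (1.05 equiv), THF, –78 °C; then MeC(O)N(OMe)Me, –78 → 0 °C
Reagents that add atoms: N-methoxy-N-methylacetamide, CON(C)C(C)=O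
Why: Bromine–lithium exchange at –78 °C is faster than any attack on the benzyl ether, and Weinreb amide acylation of the aryllithium stops at the ketone because the chelated tetrahedral adduct survives until work-up.

Step 6
Reactants: 8 1-[6-(benzyloxy)-2,4-bis(methoxymethoxy)-3-methylphenyl]ethan-1-one
Product: 9 1-[6-hydroxy-2,4-bis(methoxymethoxy)-3-methylphenyl]ethan-1-one
Conditions: H2 (1 atm), 10% Pd/C, EtOAc, rt
Reagents that add atoms: none
Why: Hydrogenolysis of the aryl benzyl ether frees only the phenol that becomes O1, while the MOM ethers and the electron-rich, hydrogen-bonded aryl ketone are inert.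

Step 7
Reactants: 9 1-[6-hydroxy-2,4-bis(methoxymethoxy)-3-methylphenyl]ethan-1-one
Product: 11 5,7-bis(methoxymethoxy)-6-methyl-4H-chromen-4-one, via enaminone 10 (not isolated)
Conditions: Me2NCH(OMe)2, toluene, 90 °C; then 1 M HCl, CH2Cl2, rt, 30 min
Reagents that add atoms: N,N-dimethylformamide dimethyl acetal, COC(OC)N(C)C
Why: Condensation of the methyl ketone with the amide acetal gives the enaminone, and brief acid treatment closes ring C by intramolecular conjugate addition of the only free phenol and loss of dimethylamine (enaminone chromone synthesis), which places the methyl at C6.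

Step 8
Reactants: 11 5,7-bis(methoxymethoxy)-6-methyl-4H-chromen-4-one
Product: 12 (2S)-5,7-bis(methoxymethoxy)-6-methyl-2-phenyl-2,3-dihydro-4H-chromen-4-one
Conditions: PhB(OH)2 (2 equiv), [Rh(OH)(cod)]2 (1.5 mol %), (S)-MeO-F12-BIPHEP (3.3 mol %), toluene/H2O 10:1, 40 °C
Reagents that add atoms: phenylboronic acid, OB(O)c1ccccc1
Why: Rhodium-catalysed asymmetric 1,4-addition of an arylboronic acid (Hayashi–Miyaura reaction) with an electron-poor biaryl bisphosphine delivers phenyl to one face of the chromone and sets C2 as S, by analogy with (S)-BINAP-type ligands giving the spatially corresponding (S)-3-arylcyclohexanones.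

Step 9
Reactants: 12 (2S)-5,7-bis(methoxymethoxy)-6-methyl-2-phenyl-2,3-dihydro-4H-chromen-4-one
Product: 13 (2S)-5,7-dihydroxy-6-methyl-2-phenyl-2,3-dihydro-4H-chromen-4-one ((S)-strobopinin)
Conditions: 3 M HCl, MeOH, 50 °C
Reagents that add atoms: none
Why: Acid-catalysed acetal cleavage removes both MOM groups without touching C2, since flavanone racemisation needs base-induced ring opening to the chalcone.

Step 10
Reactants: 14 2,4,6-trihydroxybenzaldehyde
Product: 15 2-hydroxy-4,6-bis(methoxymethoxy)benzaldehyde
Conditions: MOMCl (2.2 equiv), i-Pr2NEt, CH2Cl2, 0 °C → rt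
Reagents that add atoms: chloromethyl methyl ether, COCCl
Why: Selective O-alkylation leaves one ortho OH free, because after the first ortho MOM ether forms the remaining ortho OH is held in the hydrogen bond to the aldehyde carbonyl and is the least nucleophilic.

Step 11
Reactants: 15 2-hydroxy-4,6-bis(methoxymethoxy)benzaldehyde
Product: 18 3,5-bis(methoxymethoxy)-2-methylphenol, via aryl ethyl carbonate 16 (not isolated), via o-quinone methide 17 (not isolated)
Conditions: ClCO2Et, Et3N, THF, 0 °C; then NaBH4, H2O, 0 °C → rt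
Reagents that add atoms: ethyl chloroformate, CCOC(=O)Cl (carbonate of 16 only; none of its atoms remain in 18)
Why: Reductive deoxygenation of a salicylaldehyde: borohydride reduces the aldehyde, the carbonate shifts to the benzylic alkoxide and is expelled to give the o-quinone methide, and hydride 1,4-addition delivers the o-cresol.

Step 12
Reactants: 18 3,5-bis(methoxymethoxy)-2-methylphenol
Product: 19 1-methoxy-3,5-bis(methoxymethoxy)-2-methylbenzene
Conditions: MeI, K2CO3, acetone, reflux
Reagents that add atoms: iodomethane, CI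
Why: Williamson O-methylation of the only free phenol fixes the methyl ether next to the C-methyl group without ambiguity.

Step 13
Reactants: 19 1-methoxy-3,5-bis(methoxymethoxy)-2-methylbenzene
Product: 21 4-methoxy-2,6-bis(methoxymethoxy)-3-methylbenzaldehyde, via aryllithium 20 (not isolated)
Conditions: n-BuLi, TMEDA, THF, 0 °C; then DMF, 0 °C → rt
Reagents that add atoms: N,N-dimethylformamide, CN(C)C=O
Why: Directed ortho-metalation occurs at the C–H flanked by two chelating OMOM groups in preference to the one between OMe and OMOM, and DMF formylates the aryllithium.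

Step 14
Reactants: 21 4-methoxy-2,6-bis(methoxymethoxy)-3-methylbenzaldehyde
Product: 22 2,6-dihydroxy-4-methoxy-3-methylbenzaldehyde
Conditions: 3 M HCl, MeOH/THF, 40 °C
Reagents that add atoms: none
Why: Acid-catalysed acetal cleavage of the two MOM ethers gives a hydrogen-bond-stabilised dihydroxybenzaldehyde while the aryl methyl ether is untouched.

Step 15
Reactants: 22 2,6-dihydroxy-4-methoxy-3-methylbenzaldehyde
Product: 23 3-bromo-2,6-dihydroxy-4-methoxy-5-methylbenzaldehyde
Conditions: NBS (1.0 equiv), MeCN, 0 °C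
Reagents that add atoms: N-bromosuccinimide, O=C1CCC(=O)N1Br
Why: Electrophilic aromatic bromination at the only remaining ring C–H installs a blocking group, so that the later benzhydrol has no nucleophilic ring position to attack its own quinone methide.

Step 16
Reactants: 23 3-bromo-2,6-dihydroxy-4-methoxy-5-methylbenzaldehyde
Product: 24 4-bromo-2-[hydroxy(phenyl)methyl]-5-methoxy-6-methylbenzene-1,3-diol (racemic)
Conditions: PhMgBr (4 equiv), THF, 0 °C → rt; pH 7 buffer work-up; used crude at once
Reagents that add atoms: phenylmagnesium bromide, Br[Mg]c1ccccc1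
Why: Grignard addition to the aldehyde after two equivalents have converted the phenols into magnesium phenoxides; the carbinol may be racemic because its stereocentre is erased in the quinone methide.

Step 17
Reactants: 13 (2S)-5,7-dihydroxy-6-methyl-2-phenyl-2,3-dihydro-4H-chromen-4-one (1.2 equiv); 24 4-bromo-2-[hydroxy(phenyl)methyl]-5-methoxy-6-methylbenzene-1,3-diol
Product: 26 (2S)-8-[(S)-(3-bromo-2,6-dihydroxy-4-methoxy-5-methylphenyl)(phenyl)methyl]-5,7-dihydroxy-6-methyl-2-phenyl-2,3-dihydro-4H-chromen-4-one, via o-quinone methide 25 (not isolated)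
Conditions: TRIP (10 mol %, enantiomer chosen for the required face), 4 Å molecular sieves, CH2Cl2, 0 °C → rt, 24 added over 2 h
Reagents that add atoms: none
Why: The chiral phosphoric acid dehydrates 24 to the o-quinone methide and, hydrogen-bonded to its carbonyl and to the 7-OH of 13, steers the Michael (1,4-conjugate) addition of C8 (the only free ring position of 13, a vinylogous 1,3-dicarbonyl enol) to one face of the benzylidene carbon, which sets the methine as S and leaves C2 untouched, and any minor methine epimer is a diastereomer removable by chromatography.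

Step 18
Reactants: 26 (2S)-8-[(S)-(3-bromo-2,6-dihydroxy-4-methoxy-5-methylphenyl)(phenyl)methyl]-5,7-dihydroxy-6-methyl-2-phenyl-2,3-dihydro-4H-chromen-4-one
Product: 27 (2S)-8-[(S)-(2,6-dihydroxy-4-methoxy-3-methylphenyl)(phenyl)methyl]-5,7-dihydroxy-6-methyl-2-phenyl-2,3-dihydro-4H-chromen-4-one
Conditions: H2 (1 atm), 10% Pd/C, NaOAc, EtOAc/MeOH, rt
Reagents that add atoms: none
Why: Palladium-catalysed hydrogenolysis of the aryl C–Br bond (hydrodehalogenation), buffered by NaOAc, removes the blocking group under neutral conditions that do not epimerise either stereocentre.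

**Compound list**

1 | 2-methylbenzene-1,3-diol (2-methylresorcinol) | Cc1c(O)cccc1O | starting material
2 | 1,3-bis(methoxymethoxy)-2-methylbenzene | COCOc1cccc(OCOC)c1C | intermediate
3 | 2-[3,5-bis(methoxymethoxy)-4-methylphenyl]-4,4,5,5-tetramethyl-1,3,2-dioxaborolane | COCOc1cc(B2OC(C)(C)C(C)(C)O2)cc(OCOC)c1C | intermediate (not isolated)
4 | 3,5-bis(methoxymethoxy)-4-methylphenol | COCOc1cc(O)cc(OCOC)c1C | intermediate
5 | 2-bromo-3,5-bis(methoxymethoxy)-4-methylphenol | COCOc1cc(O)c(Br)c(OCOC)c1C | intermediate
6 | 1-(benzyloxy)-2-bromo-3,5-bis(methoxymethoxy)-4-methylbenzene | COCOc1cc(OCc2ccccc2)c(Br)c(OCOC)c1C | intermediate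
7 | [6-(benzyloxy)-2,4-bis(methoxymethoxy)-3-methylphenyl]lithium | COCOc1cc(OCc2ccccc2)c([Li])c(OCOC)c1C | intermediate (not isolated)
8 | 1-[6-(benzyloxy)-2,4-bis(methoxymethoxy)-3-methylphenyl]ethan-1-one | COCOc1cc(OCc2ccccc2)c(C(C)=O)c(OCOC)c1C | intermediate
9 | 1-[6-hydroxy-2,4-bis(methoxymethoxy)-3-methylphenyl]ethan-1-one | COCOc1cc(O)c(C(C)=O)c(OCOC)c1C | intermediate
10 | (E)-3-(dimethylamino)-1-[6-hydroxy-2,4-bis(methoxymethoxy)-3-methylphenyl]prop-2-en-1-one | COCOc1cc(O)c(C(=O)/C=C/N(C)C)c(OCOC)c1C | intermediate (not isolated)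
11 | 5,7-bis(methoxymethoxy)-6-methyl-4H-chromen-4-one | COCOc1cc2occc(=O)c2c(OCOC)c1C | intermediate
12 | (2S)-5,7-bis(methoxymethoxy)-6-methyl-2-phenyl-2,3-dihydro-4H-chromen-4-one | COCOc1cc2O[C@H](c3ccccc3)CC(=O)c2c(OCOC)c1C | intermediate
13 | (2S)-5,7-dihydroxy-6-methyl-2-phenyl-2,3-dihydro-4H-chromen-4-one | Cc1c(O)cc2O[C@H](c3ccccc3)CC(=O)c2c1O | intermediate
14 | 2,4,6-trihydroxybenzaldehyde | O=Cc1c(O)cc(O)cc1O | starting material
15 | 2-hydroxy-4,6-bis(methoxymethoxy)benzaldehyde | COCOc1cc(O)c(C=O)c(OCOC)c1 | intermediate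
16 | ethyl 2-formyl-3,5-bis(methoxymethoxy)phenyl carbonate | CCOC(=O)Oc1cc(OCOC)cc(OCOC)c1C=O | intermediate (not isolated)
17 | 3,5-bis(methoxymethoxy)-6-methylidenecyclohexa-2,4-dien-1-one | C=C1C(=O)C=C(OCOC)C=C1OCOC | intermediate (not isolated)
18 | 3,5-bis(methoxymethoxy)-2-methylphenol | Cc1c(O)cc(OCOC)cc1OCOC | intermediate
19 | 1-methoxy-3,5-bis(methoxymethoxy)-2-methylbenzene | COCOc1cc(OC)c(C)c(OCOC)c1 | intermediate
20 | [4-methoxy-2,6-bis(methoxymethoxy)-3-methylphenyl]lithium | [Li]c1c(OCOC)cc(OC)c(C)c1OCOC | intermediate (not isolated)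
21 | 4-methoxy-2,6-bis(methoxymethoxy)-3-methylbenzaldehyde | O=Cc1c(OCOC)cc(OC)c(C)c1OCOC | intermediate
22 | 2,6-dihydroxy-4-methoxy-3-methylbenzaldehyde | O=Cc1c(O)cc(OC)c(C)c1O | intermediate
23 | 3-bromo-2,6-dihydroxy-4-methoxy-5-methylbenzaldehyde | O=Cc1c(O)c(Br)c(OC)c(C)c1O | intermediate
24 | 4-bromo-2-[hydroxy(phenyl)methyl]-5-methoxy-6-methylbenzene-1,3-diol (racemic) | COc1c(Br)c(O)c(C(O)c2ccccc2)c(O)c1C | intermediate
25 | 6-benzylidene-4-bromo-5-hydroxy-3-methoxy-2-methylcyclohexa-2,4-dien-1-one | O=C1C(C)=C(OC)C(Br)=C(O)C1=Cc1ccccc1 | intermediate (not isolated)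
26 | (2S)-8-[(S)-(3-bromo-2,6-dihydroxy-4-methoxy-5-methylphenyl)(phenyl)methyl]-5,7-dihydroxy-6-methyl-2-phenyl-2,3-dihydro-4H-chromen-4-one (methine arranged as in 27) | COc1c(Br)c(O)c([C@H](c2ccccc2)c2c(O)c(C)c(O)c3c2O[C@H](c2ccccc2)CC3=O)c(O)c1C | intermediate
27 | (2S)-8-[(S)-(2,6-dihydroxy-4-methoxy-3-methylphenyl)(phenyl)methyl]-5,7-dihydroxy-6-methyl-2-phenyl-2,3-dihydro-4H-chromen-4-one (methine priorities: flavanone C8 > dihydroxyaryl > phenyl > H) | COc1cc(O)c([C@H](c2ccccc2)c2c(O)c(C)c(O)c3c2O[C@H](c2ccccc2)CC3=O)c(O)c1C | target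

**Count and risks**

Total steps: 18. Longest linear sequence: 11 steps (steps 1–9, then 17 and 18, from 2-methylresorcinol); the aryl branch is steps 10–16.

The three steps most likely to fail:

Step 17 (face selectivity of the Michael addition at a very crowded methine, and a less nucleophilic acylated ring as donor). The fallback sets out from 13 and 24 and comes back at 26. Stereocontrol by catalyst is given up: the coupling is run with an achiral acid (diphenyl hydrogen phosphate, CH2Cl2, rt), which gives 26 together with (2S)-8-[(R)-(3-bromo-2,6-dihydroxy-4-methoxy-5-methylphenyl)(phenyl)methyl]-5,7-dihydroxy-6-methyl-2-phenyl-2,3-dihydro-4H-chromen-4-one F1 in about equal amounts. Because C2 is already fixed, the two are diastereomers and are separated by preparative HPLC, and 26 goes on to step 18.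

Step 8 (an electron-rich 5,7-dioxygenated chromone is a poor acceptor, and the ee has to be proven on this substrate). The fallback sets out from 9 and comes back at 12. Claisen–Schmidt aldol condensation of 9 with benzaldehyde (KOH, EtOH, rt) gives (E)-1-[6-hydroxy-2,4-bis(methoxymethoxy)-3-methylphenyl]-3-phenylprop-2-en-1-one F2. Oxa-Michael ring closure through the only free phenol (NaOAc, EtOH, reflux) gives racemic 5,7-bis(methoxymethoxy)-6-methyl-2-phenyl-2,3-dihydro-4H-chromen-4-one F3. Preparative chiral HPLC delivers the (2S)-enantiomer 12, and the (2R)-enantiomer is racemised with base through F2 and recycled.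

Step 16 (the bis-magnesium phenoxide of 23 may be insoluble and unreactive toward PhMgBr, and 24 ionises easily on work-up). The fallback sets out from 19 and comes back at 24. Aryllithium 20, made as in step 13, is acylated with N-methoxy-N-methylbenzamide to [4-methoxy-2,6-bis(methoxymethoxy)-3-methylphenyl](phenyl)methanone F4. 3 M HCl in MeOH gives (2,6-dihydroxy-4-methoxy-3-methylphenyl)(phenyl)methanone F5, and NBS in MeCN gives (3-bromo-2,6-dihydroxy-4-methoxy-5-methylphenyl)(phenyl)methanone F6. This stable ketone is reduced with LiAlH4 (THF, 0 °C) directly before use to give 24.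

**Further compounds**

F1 | step 17 | (2S)-8-[(R)-(3-bromo-2,6-dihydroxy-4-methoxy-5-methylphenyl)(phenyl)methyl]-5,7-dihydroxy-6-methyl-2-phenyl-2,3-dihydro-4H-chromen-4-one | COc1c(Br)c(O)c([C@@H](c2ccccc2)c2c(O)c(C)c(O)c3c2O[C@H](c2ccccc2)CC3=O)c(O)c1C
F2 | step 8 | (E)-1-[6-hydroxy-2,4-bis(methoxymethoxy)-3-methylphenyl]-3-phenylprop-2-en-1-one | COCOc1cc(O)c(C(=O)/C=C/c2ccccc2)c(OCOC)c1C
F3 | step 8 | rac-5,7-bis(methoxymethoxy)-6-methyl-2-phenyl-2,3-dihydro-4H-chromen-4-one | COCOc1cc2OC(c3ccccc3)CC(=O)c2c(OCOC)c1C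
F4 | step 16 | [4-methoxy-2,6-bis(methoxymethoxy)-3-methylphenyl](phenyl)methanone | COCOc1cc(OC)c(C)c(OCOC)c1C(=O)c1ccccc1
F5 | step 16 | (2,6-dihydroxy-4-methoxy-3-methylphenyl)(phenyl)methanone | COc1cc(O)c(C(=O)c2ccccc2)c(O)c1C
F6 | step 16 | (3-bromo-2,6-dihydroxy-4-methoxy-5-methylphenyl)(phenyl)methanone | COc1c(Br)c(O)c(C(=O)c2ccccc2)c(O)c1C
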